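**Plan**
- Enabling feature: in the cyclopentane ring, the adjacent quaternary carbons Ca (CH3 and the CH2C(=O) arm) and Ce (CH3 and the enone acyl group) hold their carbon arms cis. The arm CH2 and the acyl carbon are also positions 4 and 1 of a 1,5-diketone. Bonded to each other, they are the two carbons of a ketene unit laid across 1,2-dimethylcyclopentene.
- Retrosynthesis: a temporary CH2–C(O) bond is added (a retro-aldol read backwards), giving a 2-acylcyclobutanol. The cuts that follow are the alkenyl–C(OH) bond (acetylide addition), the arm-CH to chain-C(O) bond (aldol), and the Ca–CH2 and Ce–CO bonds ([2+2]). In the chromene, O1–C8a (aryl ether coupling) and C4–C4a (Sonogashira) are cut.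
- Forward order: the cyclopentene is made first and the four-membered ring is built on it in step 4. Separately, the pyran ring is closed onto the arene in step 14. An aldol joins the two halves, an acetylide brings the last five carbons, and the final oxidation opens the cyclobutane with release of strain.
- Stereochemistry: the Ca/Ce relative configuration comes from the cis-fusing suprafacial [2+2], and the absolute configuration from the (S)-2-(methoxymethyl)pyrrolidine auxiliary. Chromene C2 comes from (R)-citramalic acid, whose tertiary C–O bond is never broken.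
- Both Z-alkenes arise by syn semihydrogenation, and three temporary stereocentres are erased in the last step.

Key step: step 4

Assumption: the (S)-auxiliary is taken to give the (1S,5S)-ketone 8; if the sense of induction proves opposite, the equally available (R)-antipode of 4 is used in steps 3 and 4 with nothing else changed.

Step 1
Reactants: 1 2-methylcyclopentanone (racemic)
Product: 2 1,2-dimethylcyclopentan-1-ol (mixture of diastereomers)
Conditions: MeMgBr, Et2O, 0 °C to rt
Reagents that add atoms: methylmagnesium bromide, C[Mg]Br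
Why: Grignard 1,2-addition to a ketone is reliable here, and the two stereocentres of 2 need no control because both disappear in step 2.

Step 2
Reactants: 2 1,2-dimethylcyclopentan-1-ol
Product: 3 1,2-dimethylcyclopentene
Conditions: p-TsOH·H2O (cat.), neat, 120 °C, product distilled off, then fractional distillation
Reagents that add atoms: none
Why: Acid-catalysed E1 dehydration of the tertiary alcohol under equilibrating conditions follows the Zaitsev rule, so the tetrasubstituted ring alkene should dominate and can be freed from its less substituted isomers by fractional distillation.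

Step 3
Reactants: 4 (S)-2-(methoxymethyl)pyrrolidine
Product: 5 1-[(2S)-2-(methoxymethyl)pyrrolidin-1-yl]ethan-1-one
Conditions: Ac2O, CH2Cl2, 0 °C to rt
Reagents that add atoms: acetic anhydride, CC(=O)OC(C)=O
Why: N-Acetylation of a secondary amine by an anhydride is fast and leaves the stereocentre next to nitrogen untouched.

Step 4
Reactants: 3 1,2-dimethylcyclopentene; 5 1-[(2S)-2-(methoxymethyl)pyrrolidin-1-yl]ethan-1-one
Product: 8 (1S,5S)-1,5-dimethylbicyclo[3.2.0]heptan-6-one, via keteniminium triflate 6 (not isolated), via cyclobutaniminium triflate 7 (not isolated)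
Conditions: Tf2O, 2,4,6-collidine, 3 (excess), ClCH2CH2Cl, −20 °C to rt; then H2O, reflux
Reagents that add atoms: water, O
Why: Tf2O activates the amide oxygen of 5 and collidine removes an acetyl proton, which gives the linear and strongly electrophilic keteniminium ion 6; the electron-rich alkene 3 attacks its central carbon (C5–C6 bond), the enamine CH2 carbon then collapses on the developing tertiary cation on the same alkene face (C1–C7 bond), and water finally hydrolyses iminium salt 7 to ketone 8. The closest known reaction type is the thermal [2+2] cycloaddition of keteniminium triflates made from tertiary acetamides, chiral 2-substituted pyrrolidine amides included, with unactivated alkenes and cycloalkenes. The only ring closed is the cyclobutane, by an intermolecular, asynchronous [2+2] closure that is suprafacial on the alkene, so a cis ring fusion to the cyclopentane is the sole strain-allowed outcome. That fusion sets the relative configuration of the two new quaternary stereocentres C1 and C5, the two CH3 groups being syn to each other and anti to the new CH2 and C=N carbons. Since the faces of 3 are equivalent and its two alkene carbons are homotopic, no regio- or diastereoselectivity is required, and the absolute configuration depends only on which alkene carbon, on a given face, meets the iminium carbon, a choice biased by the CH2OMe-bearing stereocentre beside nitrogen, which blocks one side of the C=N π-face. The step further needs ring closure to outrun proton loss from the cationic intermediate, which is secured by the proximity and high nucleophilicity of the enamine carbon and by the moderate temperature that the nucleophilic tetrasubstituted alkene permits.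

Step 5
Reactants: 9 1-bromo-3-methoxy-5-methylbenzene
Product: 10 1-iodo-3-methoxy-5-methylbenzene
Conditions: NaI, CuI (cat.), trans-N,N'-dimethylcyclohexane-1,2-diamine (cat.), 1,4-dioxane, 110 °C
Reagents that add atoms: sodium iodide, [Na+].[I-]
Why: The copper-catalysed aromatic Finkelstein exchange is driven by the low solubility of NaBr in dioxane and installs the more reactive C–I bond at the carbon that becomes C4a.

Step 6
Reactants: 10 1-iodo-3-methoxy-5-methylbenzene
Product: 11 2-bromo-1-iodo-5-methoxy-3-methylbenzene
Conditions: NBS, MeCN, 0 °C to rt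
Reagents that add atoms: N-bromosuccinimide, O=C1CCC(=O)N1Br
Why: Electrophilic aromatic bromination with NBS in MeCN attacks anisoles para to the methoxy group, and as each of the three free positions lies between two substituents this electronic preference should put bromine on the future C8a, between I and CH3.

Step 7
Reactants: 12 (R)-citramalic acid
Product: 13 2-[(4R)-2,2,4-trimethyl-5-oxo-1,3-dioxolan-4-yl]acetic acid
Conditions: 2,2-dimethoxypropane, p-TsOH (cat.), CH2Cl2, rt
Reagents that add atoms: 2,2-dimethoxypropane, COC(C)(C)OC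
Why: Acid-catalysed acetal exchange locks the α-hydroxy acid half as a five-membered dioxolanone, which tells the two carboxyl groups apart without touching the quaternary stereocentre.

Step 8
Reactants: 13 2-[(4R)-2,2,4-trimethyl-5-oxo-1,3-dioxolan-4-yl]acetic acid
Product: 15 (3R)-3-hydroxy-3-methyloxolan-2-one, via hydroxyethyl dioxolanone 14 (not isolated)
Conditions: BH3·THF, THF, 0 °C to rt; MeOH; then p-TsOH (cat.), CH2Cl2, rt
Reagents that add atoms: none
Why: Borane reduces a free carboxylic acid far faster than an ester-type carbonyl, and under acid catalysis the new primary alcohol of 14 transacylates onto the dioxolanone carbonyl (lactonisation, 5-exo-trig) with loss of acetone.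

Step 9
Reactants: 15 (3R)-3-hydroxy-3-methyloxolan-2-one
Product: 16 (3R)-3-methyloxolane-2,3-diol (lactol, anomer mixture)
Conditions: i-Bu2AlH (2.2 equiv), CH2Cl2, −78 °C
Reagents that add atoms: none
Why: Low-temperature i-Bu2AlH reduction of a γ-lactone stops at the aluminium hemiacetal after the first equivalent has been spent on the tertiary OH, and the new anomeric centre is irrelevant because the lactol reacts through its open aldehyde form.

Step 10
Reactants: 16 (3R)-3-methyloxolane-2,3-diol
Product: 17 (3R)-3-methylpent-4-yne-1,3-diol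
Conditions: dimethyl (1-diazo-2-oxopropyl)phosphonate, K2CO3, MeOH, 0 °C to rt
Reagents that add atoms: dimethyl (1-diazo-2-oxopropyl)phosphonate, CC(=O)C(=[N+]=[N-])P(=O)(OC)OC
Why: Ohira–Bestmann alkynylation (Seyferth–Gilbert homologation) traps the open hydroxy aldehyde tautomer of the lactol under mild carbonate conditions, and the fully substituted α-carbon cannot epimerise.

Step 11
Reactants: 17 (3R)-3-methylpent-4-yne-1,3-diol
Product: 18 (3R)-5-[(tert-butyldimethylsilyl)oxy]-3-methylpent-1-yn-3-ol
Conditions: TBSCl, imidazole, CH2Cl2, 0 °C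
Reagents that add atoms: tert-butyldimethylsilyl chloride, CC(C)(C)[Si](C)(C)Cl
Why: Silylation with TBSCl and imidazole distinguishes the unhindered primary from the tertiary propargylic hydroxyl on steric grounds.

Step 12
Reactants: 18 (3R)-5-[(tert-butyldimethylsilyl)oxy]-3-methylpent-1-yn-3-ol; 11 2-bromo-1-iodo-5-methoxy-3-methylbenzene
Product: 19 (3R)-1-(2-bromo-5-methoxy-3-methylphenyl)-5-[(tert-butyldimethylsilyl)oxy]-3-methylpent-1-yn-3-ol
Conditions: PdCl2(PPh3)2 (cat.), CuI (cat.), Et3N, THF, rt
Reagents that add atoms: none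
Why: Sonogashira coupling at room temperature takes place only at the C–I bond, because oxidative addition into the C–Br bond, which is para to OMe and flanked by two ortho groups, is much slower.

Step 13
Reactants: 19 (3R)-1-(2-bromo-5-methoxy-3-methylphenyl)-5-[(tert-butyldimethylsilyl)oxy]-3-methylpent-1-yn-3-ol
Product: 20 (1Z,3R)-1-(2-bromo-5-methoxy-3-methylphenyl)-5-[(tert-butyldimethylsilyl)oxy]-3-methylpent-1-en-3-ol
Conditions: H2 (1 atm), Pd/CaCO3 poisoned with Pb(OAc)2, quinoline, EtOAc, rt
Reagents that add atoms: none
Why: Syn delivery of hydrogen on the poisoned palladium surface (Lindlar-type semihydrogenation) gives the Z-alkene that places the tertiary OH next to the C–Br bond, and aryl bromide and silyl ether are inert.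

Step 14
Reactants: 20 (1Z,3R)-1-(2-bromo-5-methoxy-3-methylphenyl)-5-[(tert-butyldimethylsilyl)oxy]-3-methylpent-1-en-3-ol
Product: 21 tert-butyl{2-[(2R)-6-methoxy-2,8-dimethyl-2H-chromen-2-yl]ethoxy}dimethylsilane
Conditions: Pd(OAc)2 (cat.), 2-(di-tert-butylphosphino)-1,1'-binaphthyl (cat.), Cs2CO3, toluene, 80 °C
Reagents that add atoms: none
Why: Intramolecular palladium-catalysed aryl ether formation (Buchwald–Hartwig type C–O coupling) of an aryl bromide with a tethered tertiary alcohol closes the six-membered pyran ring, the alkoxide has no β-hydrogen to lose, the C2–O bond is never broken so the configuration is retained, and the silyl ether arm avoids the retro-aldol C–C cleavage that a β-hydroxy ester would risk.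

Step 15
Reactants: 21 tert-butyl{2-[(2R)-6-methoxy-2,8-dimethyl-2H-chromen-2-yl]ethoxy}dimethylsilane
Product: 22 2-[(2R)-6-methoxy-2,8-dimethyl-2H-chromen-2-yl]ethan-1-ol
Conditions: n-Bu4NF, THF, 0 °C to rt
Reagents that add atoms: none
Why: Fluoride cleaves the Si–O bond under conditions that leave the acid-sensitive chromene untouched.

Step 16
Reactants: 22 2-[(2R)-6-methoxy-2,8-dimethyl-2H-chromen-2-yl]ethan-1-ol
Product: 23 2-[(2R)-6-methoxy-2,8-dimethyl-2H-chromen-2-yl]acetaldehyde
Conditions: Dess–Martin periodinane, NaHCO3, CH2Cl2, 0 °C to rt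
Reagents that add atoms: none
Why: Dess–Martin oxidation in buffered CH2Cl2 stops at the aldehyde and is neither acidic enough to open the chromene nor basic enough to expel the β-aryloxide.

Step 17
Reactants: 8 (1S,5S)-1,5-dimethylbicyclo[3.2.0]heptan-6-one; 23 2-[(2R)-6-methoxy-2,8-dimethyl-2H-chromen-2-yl]acetaldehyde
Product: 25 (1S,5S)-7-{1-hydroxy-2-[(2R)-6-methoxy-2,8-dimethyl-2H-chromen-2-yl]ethyl}-1,5-dimethylbicyclo[3.2.0]heptan-6-one (epimer mixture at C7 and the carbinol carbon), via lithium enolate 24 (not isolated)
Conditions: LiN(i-Pr)2, THF, −78 °C; then 23, −78 °C; AcOH, −78 °C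
Reagents that add atoms: none
Why: Only C7 of ketone 8 bears α-hydrogens, so LiN(i-Pr)2 gives a single enolate whose directed aldol addition to the unhindered aldehyde is faster than proton transfer at −78 °C, and the two new stereocentres (C7 and the carbinol carbon) may form as a mixture since both are erased in step 20.

Step 18
Reactants: 25 the aldol from step 17; 26 2-methylbut-3-yn-2-ol
Product: 28 (1S,5S)-6-(3-hydroxy-3-methylbut-1-yn-1-yl)-7-{1-hydroxy-2-[(2R)-6-methoxy-2,8-dimethyl-2H-chromen-2-yl]ethyl}-1,5-dimethylbicyclo[3.2.0]heptan-6-ol (mixture at C6/C7/carbinol carbon), via dilithio alkynolate 27 (not isolated)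
Conditions: 26 (3.5 equiv), n-BuLi (7 equiv), THF, −78 to 0 °C; then 25, −78 to −30 °C
Reagents that add atoms: none
Why: 1,2-Addition of a lithium acetylide to a cyclobutanone is favoured by relief of angle strain and by the slim nucleophile, which tolerates the quaternary C5 next to the carbonyl, while the excess reagent first turns the free OH into a lithium aldolate that is stable to retro-aldol cleavage at low temperature; the new carbinol centre C6 is temporary.

Step 19
Reactants: 28 the alkynyl triol from step 18
Product: 29 (1S,5S)-6-[(1Z)-3-hydroxy-3-methylbut-1-en-1-yl]-7-{1-hydroxy-2-[(2R)-6-methoxy-2,8-dimethyl-2H-chromen-2-yl]ethyl}-1,5-dimethylbicyclo[3.2.0]heptan-6-ol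
Conditions: H2 (1 atm, uptake monitored), Pd/CaCO3 poisoned with Pb(OAc)2, quinoline, EtOAc, rt
Reagents that add atoms: none
Why: Lindlar-type semihydrogenation adds hydrogen syn to the alkyne of the but-2-yne-1,4-diol unit and sets the Z geometry of the future enone, the stronger adsorption of the alkyne and the quinoline poison sparing the chromene C3=C4 bond.

Step 20
Reactants: 29 the Z-alkenyl triol from step 19
Product: 31 (2Z)-4-hydroxy-1-[(1S,2S)-2-{3-[(2R)-6-methoxy-2,8-dimethyl-2H-chromen-2-yl]-2-oxopropyl}-1,2-dimethylcyclopentyl]-4-methylpent-2-en-1-one (CNP0137762.2), via acylcyclobutanol 30 (not isolated)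
Conditions: Dess–Martin periodinane, NaHCO3, CH2Cl2, 0 °C to rt; then Et3N (cat.), rt
Reagents that add atoms: none
Why: Dess–Martin periodinane can oxidise only the secondary alcohol, and the resulting 2-acylcyclobutanol 30 undergoes the strain-releasing retro-aldol cleavage known from the de Mayo reaction, which breaks the C6–C7 bond so that C6 becomes the enone carbonyl on Ce and C7 the arm CH2 on Ca, erases the three temporary stereocentres and leaves the two quaternary centres, chromene C2 and the Z-alkene untouched under conditions too mild for β-elimination of the aryloxide.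

**Compound list**
1 | 2-methylcyclopentanone (racemic) | CC1CCCC1=O | starting material
2 | 1,2-dimethylcyclopentan-1-ol (diastereomer mixture) | CC1CCCC1(C)O | intermediate
3 | 1,2-dimethylcyclopentene | CC1=C(C)CCC1 | intermediate
4 | (S)-2-(methoxymethyl)pyrrolidine | COC[C@@H]1CCCN1 | starting material
5 | 1-[(2S)-2-(methoxymethyl)pyrrolidin-1-yl]ethan-1-one | CC(=O)N1CCC[C@H]1COC | intermediate
6 | (2S)-1-ethenylidene-2-(methoxymethyl)pyrrolidinium triflate | C=C=[N+]1CCC[C@H]1COC.[O-]S(=O)(=O)C(F)(F)F | intermediate
7 | (2S)-1-[(1S,5S)-1,5-dimethylbicyclo[3.2.0]heptan-6-ylidene]-2-(methoxymethyl)pyrrolidinium triflate | COC[C@@H]1CCC[N+]1=C3C[C@]4(C)CCC[C@]34C.[O-]S(=O)(=O)C(F)(F)F | intermediate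
8 | (1S,5S)-1,5-dimethylbicyclo[3.2.0]heptan-6-one | O=C1C[C@]2(C)CCC[C@]12C | intermediate
9 | 1-bromo-3-methoxy-5-methylbenzene | COc1cc(C)cc(Br)c1 | starting material
10 | 1-iodo-3-methoxy-5-methylbenzene | COc1cc(C)cc(I)c1 | intermediate
11 | 2-bromo-1-iodo-5-methoxy-3-methylbenzene | COc1cc(C)c(Br)c(I)c1 | intermediate
12 | (R)-citramalic acid | OC(=O)[C@@](C)(CC(=O)O)O | starting material
13 | 2-[(4R)-2,2,4-trimethyl-5-oxo-1,3-dioxolan-4-yl]acetic acid | CC1(C)OC(=O)[C@@](C)(CC(=O)O)O1 | intermediate
14 | (5R)-5-(2-hydroxyethyl)-2,2,5-trimethyl-1,3-dioxolan-4-one | CC1(C)OC(=O)[C@@](C)(CCO)O1 | intermediate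
15 | (3R)-3-hydroxy-3-methyloxolan-2-one | C[C@@]1(O)CCOC1=O | intermediate
16 | (3R)-3-methyloxolane-2,3-diol (anomer mixture) | C[C@@]1(O)CCOC1O | intermediate
17 | (3R)-3-methylpent-4-yne-1,3-diol | C#C[C@@](C)(CCO)O | intermediate
18 | (3R)-5-[(tert-butyldimethylsilyl)oxy]-3-methylpent-1-yn-3-ol | C#C[C@@](C)(CCO[Si](C)(C)C(C)(C)C)O | intermediate
19 | (3R)-1-(2-bromo-5-methoxy-3-methylphenyl)-5-[(tert-butyldimethylsilyl)oxy]-3-methylpent-1-yn-3-ol | COc1cc(C)c(Br)c(c1)C#C[C@@](C)(CCO[Si](C)(C)C(C)(C)C)O | intermediate
20 | (1Z,3R)-1-(2-bromo-5-methoxy-3-methylphenyl)-5-[(tert-butyldimethylsilyl)oxy]-3-methylpent-1-en-3-ol | COc1cc(C)c(Br)c(c1)/C=C\[C@@](C)(CCO[Si](C)(C)C(C)(C)C)O | intermediate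
21 | tert-butyl{2-[(2R)-6-methoxy-2,8-dimethyl-2H-chromen-2-yl]ethoxy}dimethylsilane | COc1cc(C)c2c(c1)C=C[C@@](C)(CCO[Si](C)(C)C(C)(C)C)O2 | intermediate
22 | 2-[(2R)-6-methoxy-2,8-dimethyl-2H-chromen-2-yl]ethan-1-ol | COc1cc(C)c2c(c1)C=C[C@@](C)(CCO)O2 | intermediate
23 | 2-[(2R)-6-methoxy-2,8-dimethyl-2H-chromen-2-yl]acetaldehyde | COc1cc(C)c2c(c1)C=C[C@@](C)(CC=O)O2 | intermediate
24 | lithium enolate of 8 (lithium (1S,5S)-1,5-dimethylbicyclo[3.2.0]hept-6-en-6-olate) | [Li]OC1=C[C@]2(C)CCC[C@]12C | intermediate
25 | (1S,5S)-7-{1-hydroxy-2-[(2R)-6-methoxy-2,8-dimethyl-2H-chromen-2-yl]ethyl}-1,5-dimethylbicyclo[3.2.0]heptan-6-one (C7 and carbinol carbon undefined) | COc1cc(C)c2c(c1)C=C[C@@](C)(CC(O)C3[C@]4(C)CCC[C@]4(C)C3=O)O2 | intermediate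
26 | 2-methylbut-3-yn-2-ol | C#CC(C)(C)O | starting material
27 | dilithio derivative of 26 (lithium 4-lithio-2-methylbut-3-yn-2-olate) | [Li]C#CC(C)(C)O[Li] | intermediate
28 | (1S,5S)-6-(3-hydroxy-3-methylbut-1-yn-1-yl)-7-{1-hydroxy-2-[(2R)-6-methoxy-2,8-dimethyl-2H-chromen-2-yl]ethyl}-1,5-dimethylbicyclo[3.2.0]heptan-6-ol (C6, C7 and carbinol carbon undefined) | COc1cc(C)c2c(c1)C=C[C@@](C)(CC(O)C3[C@]4(C)CCC[C@]4(C)C3(O)C#CC(C)(C)O)O2 | intermediate
29 | (1S,5S)-6-[(1Z)-3-hydroxy-3-methylbut-1-en-1-yl]-7-{1-hydroxy-2-[(2R)-6-methoxy-2,8-dimethyl-2H-chromen-2-yl]ethyl}-1,5-dimethylbicyclo[3.2.0]heptan-6-ol (C6, C7 and carbinol carbon undefined) | COc1cc(C)c2c(c1)C=C[C@@](C)(CC(O)C3[C@]4(C)CCC[C@]4(C)C3(O)/C=C\C(C)(C)O)O2 | intermediate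
30 | 1-{(1S,5S)-6-hydroxy-6-[(1Z)-3-hydroxy-3-methylbut-1-en-1-yl]-1,5-dimethylbicyclo[3.2.0]heptan-7-yl}-2-[(2R)-6-methoxy-2,8-dimethyl-2H-chromen-2-yl]ethan-1-one (C6 and C7 undefined) | COc1cc(C)c2c(c1)C=C[C@@](C)(CC(=O)C3[C@]4(C)CCC[C@]4(C)C3(O)/C=C\C(C)(C)O)O2 | intermediate
31 | (2Z)-4-hydroxy-1-[(1S,2S)-2-{3-[(2R)-6-methoxy-2,8-dimethyl-2H-chromen-2-yl]-2-oxopropyl}-1,2-dimethylcyclopentyl]-4-methylpent-2-en-1-one (CNP0137762.2) | COc1cc(C)c2c(c1)C=C[C@@](C)(CC(=O)C[C@]1(C)CCC[C@]1(C)C(=O)/C=C\C(C)(C)O)O2 | target

**Step count**
- Total step count: 20.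
- Longest linear sequence: 14 steps (12 to 31, steps 7 to 20).

**Steps most likely to fail**

Risk 1, step 4. The single CH2OMe arm may discriminate poorly between the two enantiomeric orientations of the alkene. The cationic intermediate may also lose a proton instead of closing the ring.

The fallback sets out from alkene 3. Dichloroketene F1, generated from trichloroacetyl chloride with Zn(Cu) in Et2O, adds in a concerted ketene [2+2] to give (±)-cis-7,7-dichloro-1,5-dimethylbicyclo[3.2.0]heptan-6-one F2. Zn in AcOH removes both chlorines and gives (±)-cis-1,5-dimethylbicyclo[3.2.0]heptan-6-one F3.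

The racemate is resolved by addition of lithiated (S)-N,S-dimethyl-S-phenylsulfoximine F4 and chromatographic separation of the diastereomeric β-hydroxysulfoximines. Thermolysis of the β-hydroxysulfoximine adduct of the (1S,5S)-ketone F5 in refluxing butan-2-ol brings the route back at 8.

Risk 2, step 14. On palladium, the Z-allylic tertiary alkoxide may decay by ionisation, C–C cleavage or Z-to-E isomerisation of the styrene faster than C–O reductive elimination occurs at the crowded, electron-rich aryl centre.

The fallback sets out from 20. Hydrogenation of the alkene with H2 and RhCl(PPh3)3, which spares the aryl bromide, gives (3S)-1-(2-bromo-5-methoxy-3-methylphenyl)-5-[(tert-butyldimethylsilyl)oxy]-3-methylpentan-3-ol F6. The spatial arrangement is unchanged, and only the descriptor changes through ligand ranking.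

The same type of aryl ether coupling is then run on this saturated, flexible tether, the classical substrate type. It gives tert-butyl{2-[(2S)-6-methoxy-2,8-dimethyl-3,4-dihydro-2H-chromen-2-yl]ethoxy}dimethylsilane F7. Dehydrogenation of C3–C4 with DDQ in refluxing dioxane introduces the double bond afterwards and brings the route back at 21.

Risk 3, step 19. The alkyne lies between two fully substituted carbinol carbons and may bind only slowly to the poisoned surface, so hydrogenation of the chromene C3=C4 bond or over-reduction could compete.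

The fallback sets out from 25 and avoids any hydrogenation in the presence of the chromene. Commercial ethyl (Z)-3-iodoacrylate and MeMgBr (2.2 equiv) give (Z)-4-iodo-2-methylbut-3-en-2-ol F8. Deprotonation with MeLi and iodine–lithium exchange with t-BuLi at −78 °C give the configurationally stable dilithio (Z)-alkenyl alkoxide F9. This adds to the cyclobutanone carbonyl of 25 and brings the route back at 29, replacing steps 18 and 19.

**Further compounds**
F1 | step 4 | dichloroketene | ClC(Cl)=C=O
F2 | step 4 | (±)-cis-7,7-dichloro-1,5-dimethylbicyclo[3.2.0]heptan-6-one (racemate, ring fusion necessarily cis) | O=C1C(Cl)(Cl)C2(C)CCCC12C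
F3 | step 4 | (±)-cis-1,5-dimethylbicyclo[3.2.0]heptan-6-one (racemate, ring fusion necessarily cis) | O=C1CC2(C)CCCC12C
F4 | step 4 | lithiated (S)-N,S-dimethyl-S-phenylsulfoximine | CN=[S@@](C[Li])(=O)c1ccccc1
F5 | step 4 | β-hydroxysulfoximine adduct of the (1S,5S)-ketone (C6 undefined) | CN=[S@@](CC1(O)C[C@]2(C)CCC[C@]12C)(=O)c1ccccc1
F6 | step 14 | (3S)-1-(2-bromo-5-methoxy-3-methylphenyl)-5-[(tert-butyldimethylsilyl)oxy]-3-methylpentan-3-ol | COc1cc(C)c(Br)c(c1)CC[C@@](C)(CCO[Si](C)(C)C(C)(C)C)O
F7 | step 14 | tert-butyl{2-[(2S)-6-methoxy-2,8-dimethyl-3,4-dihydro-2H-chromen-2-yl]ethoxy}dimethylsilane | COc1cc(C)c2c(c1)CC[C@@](C)(CCO[Si](C)(C)C(C)(C)C)O2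
F8 | step 19 | (Z)-4-iodo-2-methylbut-3-en-2-ol | I/C=C\C(C)(C)O
F9 | step 19 | dilithio (Z)-alkenyl alkoxide (lithium (Z)-4-lithio-2-methylbut-3-en-2-olate) | [Li]/C=C\C(C)(C)O[Li]
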